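**Retrosynthetic overview**
1. Presumed biogenesis: two tyrosine-derived arylpyruvate (C6–C3) units combine. The benzylic carbon of one adds to the keto carbon of the other (C4–C5), and the new carbinol O closes onto the nucleophile's carboxyl (O1–C2). The electrophilic unit loses CO2 and the C3 oxygen leaves as water.
2. 10 ⇒ isotetronic acid 6 (= 10 + H2O) by a redox-neutral 1,4-dehydration. It expels the C3–O and creates the (Z)-benzylidene in one operation, so no triflate reduction and no separate oxidation are needed.
3. 6 ⇒ 4-hydroxyphenylpyruvic acid 4 + arylacetaldehyde 3. The second unit is used already decarboxylated, which makes the crossed aldol selective. The only ring is formed here, C4–C5 first, then O1–C2.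
4. 3 ⇒ 3-bromo-4-methoxybenzaldehyde 1 by C1 homologation. Br and OMe are bought in place and no protecting groups are used.

Assumption: the target has no stereocentre (it is achiral), so "single enantiomer" is read as the single (Z)-alkene isomer drawn.

Step 1
Reactants: 1 3-bromo-4-methoxybenzaldehyde
Product: 3 2-(3-bromo-4-methoxyphenyl)acetaldehyde, via E/Z methyl enol ether 2 (not isolated)
Conditions: MeOCH2PPh3Cl (1.3 equiv), KOtBu (1.3 equiv), THF, 0 °C to rt; then 2 M aq HCl, THF, 50 °C
Reagents that add atoms: (methoxymethyl)triphenylphosphonium chloride COC[P+](c1ccccc1)(c1ccccc1)c1ccccc1.[Cl-]; water O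
Why: Wittig methoxymethylenation followed by enol-ether hydrolysis is the standard one-carbon homologation of ArCHO to ArCH2CHO; the aryl bromide and aryl methyl ether are inert and no stereocentre is made.

Step 2
Reactants: 3 2-(3-bromo-4-methoxyphenyl)acetaldehyde; 4 3-(4-hydroxyphenyl)-2-oxopropanoic acid (4-hydroxyphenylpyruvic acid, 1.2 equiv)
Product: 6 rac-5-(3-bromo-4-methoxybenzyl)-3-hydroxy-4-(4-hydroxyphenyl)furan-2(5H)-one, via open-chain aldol acid 5 (not isolated)
Conditions: K2CO3 (2.5 equiv), degassed H2O–MeOH, N2, slow addition of 3, 0 °C to rt; then 3 M HCl to pH 1, 40 °C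
Reagents that add atoms: none
Why: Erlenmeyer-type crossed aldol–lactonisation (isotetronic acid synthesis): the benzylic C–H of 4 is the most acidic carbon acid present, and its soft enolate adds to the aldehyde, which is far more electrophilic than the enolised keto-carboxylate (this suppresses the homodimer); slow addition limits self-aldol of 3, and acidification closes the γ-lactone, which rests as its enol; the new C5 stereocentre is racemic and is erased in step 3.

Step 3
Reactants: 6 rac-5-(3-bromo-4-methoxybenzyl)-3-hydroxy-4-(4-hydroxyphenyl)furan-2(5H)-one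
Product: 10 (Z)-5-(3-bromo-4-methoxybenzylidene)-4-(4-hydroxyphenyl)furan-2(5H)-one, via bis(trifluoroacetate) 7 (not isolated), via deconjugated 2(3H)-furanone 8 (not isolated), via target O-trifluoroacetate 9 (not isolated)
Conditions: TFAA (2.3 equiv), Et3N (6 equiv), MeCN, 0 °C; then 60 °C; then H2O, rt
Reagents that add atoms: none
Why: Proposed new method: 6 is the target plus one H2O, so no external redox reagent is needed; O-trifluoroacetylation turns the C3 enol oxygen into a leaving group; Et3N reversibly removes the acidic γ-H at C5 (the same deprotonation that racemises γ-substituted butenolides), and kinetic α-protonation gives the deconjugated tautomer 8 (compare the β-/α-angelica lactone equilibrium); in 8 the C3–O2CCF3 bond is allylic and vinylogously assisted by the ring oxygen, so it leaves in a 1,4-(E1/E2′) elimination together with a benzylic H, through the same acyloxyallyl cation that mediates the familiar dehydration of 5-benzyl-5-hydroxybutenolides; no 1,2-elimination can compete because C4 carries no H, and unproductive tautomers return to the pool; the Z-alkene is the thermodynamic isomer because an E-aryl group would clash with the C4 aryl (A1,3 strain); the aryl trifluoroacetate 9 hydrolyses when water is added; closest known reaction types are base-mediated butenolide deconjugation, 1,4-elimination of allylic esters to dienes, and lactol dehydration to γ-ylidenebutenolides.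

**Compound list**
1 | 3-bromo-4-methoxybenzaldehyde | COc1ccc(C=O)cc1Br | starting material
2 | 2-bromo-1-methoxy-4-(2-methoxyvinyl)benzene (E/Z mixture) | COC=Cc1ccc(OC)c(Br)c1 | intermediate
3 | 2-(3-bromo-4-methoxyphenyl)acetaldehyde | COc1ccc(CC=O)cc1Br | intermediate
4 | 3-(4-hydroxyphenyl)-2-oxopropanoic acid | OC(=O)C(=O)Cc1ccc(O)cc1 | starting material
5 | 5-(3-bromo-4-methoxyphenyl)-4-hydroxy-3-(4-hydroxyphenyl)-2-oxopentanoic acid (racemic diastereomer mixture, potassium salt in the flask) | COc1ccc(CC(O)C(c2ccc(O)cc2)C(=O)C(=O)O)cc1Br | intermediate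
6 | rac-5-(3-bromo-4-methoxybenzyl)-3-hydroxy-4-(4-hydroxyphenyl)furan-2(5H)-one | COc1ccc(CC2OC(=O)C(O)=C2c2ccc(O)cc2)cc1Br | intermediate
7 | rac-5-(3-bromo-4-methoxybenzyl)-3-(trifluoroacetoxy)-4-[4-(trifluoroacetoxy)phenyl]furan-2(5H)-one | COc1ccc(CC2OC(=O)C(OC(=O)C(F)(F)F)=C2c2ccc(OC(=O)C(F)(F)F)cc2)cc1Br | intermediate
8 | rac-5-(3-bromo-4-methoxybenzyl)-3-(trifluoroacetoxy)-4-[4-(trifluoroacetoxy)phenyl]furan-2(3H)-one | COc1ccc(CC2=C(c3ccc(OC(=O)C(F)(F)F)cc3)C(OC(=O)C(F)(F)F)C(=O)O2)cc1Br | intermediate
9 | (Z)-4-[2-(3-bromo-4-methoxybenzylidene)-5-oxo-2,5-dihydrofuran-3-yl]phenyl trifluoroacetate | COc1ccc(/C=C2\OC(=O)C=C2c2ccc(OC(=O)C(F)(F)F)cc2)cc1Br | intermediate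
10 | (Z)-5-(3-bromo-4-methoxybenzylidene)-4-(4-hydroxyphenyl)furan-2(5H)-one | COc1ccc(/C=C2\OC(=O)C=C2c2ccc(O)cc2)cc1Br | target

**Step count and risks**
Total step count: 3. Longest linear sequence: 3 (1 → 3 → 6 → 10).

Most likely to fail is step 3. The enol trifluoroacetate may stay as the conjugated tautomer, or its dienolate may be C-acylated. The fallback splits the internal redox into a separate reduction and oxidation.
- It sets out from 6. P(NMe2)3 in toluene (−78 °C to rt) forms the Kukhtin–Ramirez adduct of the α-keto-lactone tautomer. After protonation at C3, this adduct loses the phosphoramide oxide together with the benzylic C4–H, giving 5-(3-bromo-4-methoxybenzyl)-4-(4-hydroxyphenyl)furan-2(5H)-one F1.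
- DDQ in warm dioxane abstracts hydride from the p-methoxy-activated benzylic CH2 of F1. Loss of the acidic C5–H then gives the Z-benzylidene, and the route is rejoined at 10.

Second is step 2, which can suffer from self-aldol of 3, homodimerisation of 4, or air oxidation of 4 in base. The fallback replaces the aqueous thermodynamic enolate with a directed Lewis-acid aldol of a preformed nucleophile.
- It sets out from 4. MeOH with catalytic H2SO4 gives methyl 3-(4-hydroxyphenyl)-2-oxopropanoate F2.
- TMSCl/Et3N gives methyl (Z)-2-(trimethylsilyloxy)-3-[4-(trimethylsilyloxy)phenyl]acrylate F3.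
- Mukaiyama aldol of F3 with 3 (BF3·OEt2, CH2Cl2, −78 °C) and aqueous acid work-up give methyl 5-(3-bromo-4-methoxyphenyl)-4-hydroxy-3-(4-hydroxyphenyl)-2-oxopentanoate F4. F4 lactonises on standing with acid, and the route is rejoined at 6.

Third is step 1, where the electron-rich arylacetaldehyde may oligomerise during the acidic enol-ether hydrolysis. The fallback makes the aldehyde by decarboxylation of a C6–C3 glycidic acid instead of by a Wittig reaction.
- It sets out from 1. Darzens condensation with methyl chloroacetate/NaOMe gives methyl 3-(3-bromo-4-methoxyphenyl)oxirane-2-carboxylate F5.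
- NaOH gives sodium 3-(3-bromo-4-methoxyphenyl)oxirane-2-carboxylate F6.
- Buffering with AcOH at 40 °C triggers ring-opening decarboxylation, and the route is rejoined at 3.

**Further compounds**
F1 | step 3 | rac-5-(3-bromo-4-methoxybenzyl)-4-(4-hydroxyphenyl)furan-2(5H)-one | COc1ccc(CC2OC(=O)C=C2c2ccc(O)cc2)cc1Br
F2 | step 2 | methyl 3-(4-hydroxyphenyl)-2-oxopropanoate | COC(=O)C(=O)Cc1ccc(O)cc1
F3 | step 2 | methyl (Z)-2-(trimethylsilyloxy)-3-[4-(trimethylsilyloxy)phenyl]acrylate | COC(=O)/C(O[Si](C)(C)C)=C/c1ccc(O[Si](C)(C)C)cc1
F4 | step 2 | methyl 5-(3-bromo-4-methoxyphenyl)-4-hydroxy-3-(4-hydroxyphenyl)-2-oxopentanoate (racemic diastereomer mixture) | COC(=O)C(=O)C(c1ccc(O)cc1)C(O)Cc1ccc(OC)c(Br)c1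
F5 | step 1 | methyl 3-(3-bromo-4-methoxyphenyl)oxirane-2-carboxylate (racemic, mainly trans) | COC(=O)C1OC1c1ccc(OC)c(Br)c1
F6 | step 1 | sodium 3-(3-bromo-4-methoxyphenyl)oxirane-2-carboxylate (racemic) | [Na+].[O-]C(=O)C1OC1c1ccc(OC)c(Br)c1
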